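The pitfall: both earlier runs hold 0.95 equiv of second nucleophile from the start, so neither shows a slow feed of it.

| flask | substrate | first nucleophile | second nucleophile | remark | time |
|---|---|---|---|---|---|
| north-east | 0.050 M | 2.5 equiv | 0.95 equiv | run made earlier |  |
| south | 0.050 M | 3.8 equiv | 0.95 equiv | run made earlier |  |
| oak | 0.050 M (fed, over 12 h) | 2.50 equiv | 0.950 equiv | all else is in the flask from the start; the feed brings no volume worth counting | 2.5 d |
| ash | 0.050 M (fed, over 50 h) | 2.50 equiv | 0.950 equiv | all else is in the flask from the start; the feed brings no volume worth counting | 2.5 d |
| maple | 0.050 M | 2.50 equiv | 0.950 equiv (fed, over 50 h) | all else is in the flask from the start; the feed brings no volume worth counting | 2.5 d |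
| larch | 0.050 M | 2.50 equiv | 0.950 equiv | everything together at the start | 2.5 d |

- north-east (time / d: target / %): 0.625: 32.8; 1.25: 52.1; 2.08: 68.0; 2.50: 72.7
- south (time / h: target / %): 2.50: 9.8; 6.00: 21.4; 12.0: 37.5; 20.0: 53.2

(standard deviation of a reading: 0.5 percentage points)

- the flask that comes out highest in amount of target, in percent of the substrate charged, or "all alike" when all lie within 1.5 percentage points (oak / ash / maple / larch / all alike)
- target at the end, in percent of the substrate charged, oak
- target at the end, in percent of the substrate charged, ash
- target at the end, in percent of the substrate charged, maple
- target at the end, in percent of the substrate charged, larch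

With first nucleophile at 2.5 equiv, I treat the loss of substrate as pseudo-first-order. Counting the first north-east reading of target as substrate lost gives 0.636 /d for the clearance rate, the first-order rate constant of substrate loss at these charges, a reading with its scatter. The first south reading, counted the same way, gives 0.990 /d, a factor 1.56 for a factor 1.52 in first nucleophile, so I let clearance follow that charge.

From clearance I reckon 20.4% of the substrate left in larch. A steady feed gives each portion only its remaining time, so for oak, whose 12 h feed is shorter than the clearance time, the inverse of the clearance rate, of 37.7 h, I reckon 24.0% left, and for ash, fed over 50 h, 42.5% left. Against that reckoned loss the last north-east reading puts 91.3% of the substrate lost into target, so I reckon oak at 69.4%, ash at 52.5% and larch, the north-east recipe, at 72.7%. I give maple larch's clearance, and neither earlier run has a feed of second nucleophile, so I put maple level with larch.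

The forecast names larch highest, with oak 69.8%, ash 52.5%, maple 72% and larch 73%, maple “barely below larch”. The flasks give oak 70.0%, ash 54.6%, maple 74.8% and larch 72.6%, so maple stands highest.

    substrate ⇌ intermediate (K = 0.0140, k = 0.00560 /min)
    first nucleophile + intermediate → target (k = 0.310 /M/min)
    second nucleophile + intermediate → other capture product (k = 0.0960 /M/min)
    second nucleophile ⇌ dormant form (K = 1.60, k = 5.10 × 10⁻⁴ /min)
    crystals ⇌ target, rate k5*(cs5 - [target]) while solid is left; crystals form when [target] > cs5 (solubility = 7.10 mM, k = 0.0260 /min)

Clearance reckoned 20.4% of the substrate left in larch and 42.5% in ash; those flasks hold 20.8% and 41.2% of substrate. The selectivity factor, capture of intermediate by first nucleophile over capture by second nucleophile, climbs in larch from 8.50 at the start to 15.7 at the end. Maple starts without second nucleophile and ends at 12, holding less other capture product than larch, 3.16% against 6.29%. A neighbour of maple charged with 0.013 M of substrate, same equivalents, its clearance scaled by that charge, reckons at 66.1% of its substrate left, and it holds 62%.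

The earlier runs and the new flask are calculated for substances that don't exist; noise was put on by code.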